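**Retrosynthetic overview**
1. The ten-membered carbocycle is closed last, at C4–C5, by an intramolecular Nozaki–Hiyama–Kishi coupling of a (Z)-vinyl iodide with a C5 aldehyde; oxidation of the carbinol gives the Z-enone.
2. The open chain is joined at C9=C10 by a Wittig olefination of an east epoxy-lactol with a west ester ylide; the (E)-enoate is reduced and epoxidised (Sharpless, D-tartrate) to set C9/C10.
3. East fragment: a β-keto δ-lactone enol triflate is allylated (Stille), so the tetrasubstituted C7=C11 geometry is fixed by a ring; reduction and Sharpless epoxidation (L-tartrate) set C7/C11, and an oxidative lactonisation tells the two CH2OH groups apart.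
4. West fragment: a Stork–Zhao olefination gives the (Z)-vinyl iodide, whose homoallylic iodide alkylates an ester-stabilised ylide.
5. Ring order: spiro-oxirane (step 5), fused oxirane (step 17), ten-membered ring (step 19).

Labels used in the text (target carbons): ring C1H2–C2H2–C3H=C4(CH3)–C5(=O)–C6H2–C7(spiro)–C8H2–C9H–C10, fused oxirane on C9/C10, C14 = CH2OAc on C10, C11 = exocyclic oxirane carbon on C7 carrying CH3 and C12H2OAc.

Assumption: reagents bought and used as such (allyltributylstannane, ethyltriphenylphosphonium iodide, both diethyl tartrates) are not counted as steps; the anomeric carbon of 9 and the carbinol carbon of 26 are carried as epimer mixtures because both become sp2 later.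

**East fragment**

Step 1
Reactants: 1 ethyl 2-methyl-3-oxobutanoate
Product: 3 4-hydroxy-3-methyl-5,6-dihydro-2H-pyran-2-one, via hydroxy keto ester 2 (not isolated)
Conditions: NaH, THF, 0 °C; n-BuLi, 0 °C; CH2O gas (from cracked paraformaldehyde), −20 °C → rt; then 1 M NaOH, rt; HCl to pH 1
Reagents that add atoms: formaldehyde, C=O
Why: Weiler dianion hydroxymethylation at the terminal carbon followed by lactonisation of the δ-hydroxy β-keto ester gives the enolised β-keto δ-lactone (no stereocentre).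

Step 2
Reactants: 3 4-hydroxy-3-methyl-5,6-dihydro-2H-pyran-2-one
Product: 4 3-methyl-2-oxo-5,6-dihydro-2H-pyran-4-yl trifluoromethanesulfonate
Conditions: Tf2O, Et3N, CH2Cl2, −78 °C
Reagents that add atoms: trifluoromethanesulfonic anhydride, O=S(=O)(OS(=O)(=O)C(F)(F)F)C(F)(F)F
Why: O-sulfonylation of the vinylogous acid gives a cyclic enol triflate in which the ring holds the lactone carbonyl (C12) cis to the ring CH2 (C8).

Step 3
Reactants: 4 3-methyl-2-oxo-5,6-dihydro-2H-pyran-4-yl trifluoromethanesulfonate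
Product: 5 3-methyl-4-(prop-2-en-1-yl)-5,6-dihydro-2H-pyran-2-one
Conditions: allylSnBu3 (1.2 equiv), Pd(PPh3)4 (5 mol %), LiCl (3 equiv), THF, 60 °C
Reagents that add atoms: allyltributylstannane, C=CC[Sn](CCCC)(CCCC)CCCC
Why: Stille cross-coupling of the enol triflate puts the allyl group (the masked C6–C5 aldehyde arm) on C7 trans to C12, the tetrasubstituted alkene geometry being fixed by the ring.

Step 4
Reactants: 5 3-methyl-4-(prop-2-en-1-yl)-5,6-dihydro-2H-pyran-2-one
Product: 6 (2Z)-2-methyl-3-(prop-2-en-1-yl)pent-2-ene-1,5-diol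
Conditions: LiAlH4, Et2O, 0 °C
Reagents that add atoms: none
Why: Hydride 1,2-reduction of the unsaturated lactone opens the ring to the diol, whose Z geometry is inherited from the ring.

Step 5
Reactants: 6 (2Z)-2-methyl-3-(prop-2-en-1-yl)pent-2-ene-1,5-diol
Product: 7 2-[(2R,3S)-3-(hydroxymethyl)-3-methyl-2-(prop-2-en-1-yl)oxiran-2-yl]ethan-1-ol
Conditions: Ti(OiPr)4 (0.3 equiv), L-(+)-diethyl tartrate (0.36 equiv), t-BuOOH (2 equiv, in decane), 4 Å molecular sieves, CH2Cl2, −20 °C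
Reagents that add atoms: tert-butyl hydroperoxide, CC(C)(C)OO
Why: Sharpless asymmetric epoxidation of the tetrasubstituted allylic alcohol, in which the L-(+)-tartrate selects the face that gives the C11 quaternary centre and, by syn addition to the Z alkene, the C7 spiro centre of the target, while the terminal alkene is inert.

Step 6
Reactants: 7 2-[(2R,3S)-3-(hydroxymethyl)-3-methyl-2-(prop-2-en-1-yl)oxiran-2-yl]ethan-1-ol
Product: 10 (1S,6R)-1-methyl-6-(prop-2-en-1-yl)-3,7-dioxabicyclo[4.1.0]heptan-4-one, via hydroxy aldehyde 8 (not isolated), via lactol 9 (not isolated)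
Conditions: TEMPO (0.2 equiv), PhI(OAc)2 (2.5 equiv), CH2Cl2, rt
Reagents that add atoms: none
Why: Oxoammonium (TEMPO) oxidation attacks the unhindered primary alcohol rather than the neopentylic one on the quaternary oxirane carbon, and the hydroxy aldehyde closes to the cis-fused lactol and is oxidised on to the δ-lactone, so the two hydroxyls are told apart without protecting groups.

Step 7
Reactants: 10 (1S,6R)-1-methyl-6-(prop-2-en-1-yl)-3,7-dioxabicyclo[4.1.0]heptan-4-one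
Product: 9 (1S,6R)-1-methyl-6-(prop-2-en-1-yl)-3,7-dioxabicyclo[4.1.0]heptan-4-ol
Conditions: iBu2AlH (1.1 equiv), CH2Cl2, −78 °C
Reagents that add atoms: none
Why: Partial hydride reduction of the lactone stops at the aluminium hemiacetal and gives the lactol (both anomers), a stable cyclic form of the sensitive β,γ-epoxy aldehyde.

**West fragment**

Step 8
Reactants: 11 propane-1,3-diol
Product: 12 3-{[tert-butyl(dimethyl)silyl]oxy}propan-1-ol
Conditions: NaH (1.0 equiv), THF, 0 °C → rt; TBSCl (1.0 equiv)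
Reagents that add atoms: tert-butyl(chloro)dimethylsilane, CC(C)(C)[Si](C)(C)Cl
Why: O-silylation of the sparingly soluble monosodium alkoxide gives selective monoprotection of the symmetrical diol.

Step 9
Reactants: 12 3-{[tert-butyl(dimethyl)silyl]oxy}propan-1-ol
Product: 13 3-{[tert-butyl(dimethyl)silyl]oxy}propanal
Conditions: TEMPO (0.1 equiv), PhI(OAc)2 (1.1 equiv), CH2Cl2, rt
Reagents that add atoms: none
Why: TEMPO-catalysed oxidation takes the primary alcohol to the aldehyde without over-oxidation.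

Step 10
Reactants: 13 3-{[tert-butyl(dimethyl)silyl]oxy}propanal
Product: 14 tert-butyl{[(3Z)-4-iodopent-3-en-1-yl]oxy}dimethylsilane
Conditions: [Ph3PCH2CH3]I, n-BuLi, THF, rt; I2, −78 °C; NaN(SiMe3)2, −20 °C; then 13, −78 → −20 °C
Reagents that add atoms: ethyltriphenylphosphonium iodide, CC[P+](c1ccccc1)(c1ccccc1)c1ccccc1.[I-]; iodine, I-I
Why: Stork–Zhao Wittig olefination with the α-iodo ylide gives the trisubstituted (Z)-vinyl iodide (iodine cis to the chain) under kinetic control.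

Step 11
Reactants: 14 tert-butyl{[(3Z)-4-iodopent-3-en-1-yl]oxy}dimethylsilane
Product: 15 (3Z)-4-iodopent-3-en-1-ol
Conditions: HF·pyridine, THF, 0 °C → rt
Reagents that add atoms: none
Why: Fluoride-driven desilylation frees the primary alcohol and leaves the vinyl iodide untouched.

Step 12
Reactants: 15 (3Z)-4-iodopent-3-en-1-ol
Product: 16 (2Z)-2,5-diiodopent-2-ene
Conditions: PPh3, I2, imidazole, CH2Cl2, 0 °C
Reagents that add atoms: iodine, I-I
Why: Appel-type iodination proceeds by SN2 displacement of the alkoxyphosphonium at the primary carbon.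

Step 13
Reactants: 16 (2Z)-2,5-diiodopent-2-ene; 17 ethyl (triphenyl-lambda5-phosphanylidene)acetate
Product: 18 [(5Z)-1-ethoxy-6-iodo-1-oxohept-5-en-2-yl]triphenylphosphonium iodide
Conditions: MeCN, 80 °C (1:1)
Reagents that add atoms: none
Why: C-alkylation (SN2) of the ester-stabilised ylide by the primary alkyl iodide gives the α-branched phosphonium salt, the vinyl iodide being inert.

Step 14
Reactants: 18 [(5Z)-1-ethoxy-6-iodo-1-oxohept-5-en-2-yl]triphenylphosphonium iodide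
Product: 19 ethyl (5Z)-6-iodo-2-(triphenyl-lambda5-phosphanylidene)hept-5-enoate
Conditions: 1 M NaOH, CH2Cl2, 0 °C
Reagents that add atoms: none
Why: Deprotonation of the acidic C–H between phosphorus and the ester gives the stabilised α-branched ylide.

**Union and endgame**

Step 15
Reactants: 9 (1S,6R)-1-methyl-6-(prop-2-en-1-yl)-3,7-dioxabicyclo[4.1.0]heptan-4-ol; 19 ethyl (5Z)-6-iodo-2-(triphenyl-lambda5-phosphanylidene)hept-5-enoate
Product: 20 ethyl (2E,5Z)-2-{2-[(2R,3S)-3-(hydroxymethyl)-3-methyl-2-(prop-2-en-1-yl)oxiran-2-yl]ethylidene}-6-iodohept-5-enoate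
Conditions: toluene, 80 °C
Reagents that add atoms: none
Why: Wittig olefination through the open hydroxy-aldehyde form of the lactol, in which the ester-stabilised α-branched ylide gives the (E)-enoate (C8 cis to C1), the geometry needed for the cis-fused 9,10-oxirane.

Step 16
Reactants: 20 ethyl (2E,5Z)-2-{2-[(2R,3S)-3-(hydroxymethyl)-3-methyl-2-(prop-2-en-1-yl)oxiran-2-yl]ethylidene}-6-iodohept-5-enoate
Product: 21 (2E,5Z)-2-{2-[(2R,3S)-3-(hydroxymethyl)-3-methyl-2-(prop-2-en-1-yl)oxiran-2-yl]ethylidene}-6-iodohept-5-en-1-ol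
Conditions: iBu2AlH (3.5 equiv), CH2Cl2, −78 °C
Reagents that add atoms: none
Why: Hydride 1,2-reduction of the enoate gives the allylic alcohol without touching the oxirane or the vinyl iodide at low temperature.

Step 17
Reactants: 21 (2E,5Z)-2-{2-[(2R,3S)-3-(hydroxymethyl)-3-methyl-2-(prop-2-en-1-yl)oxiran-2-yl]ethylidene}-6-iodohept-5-en-1-ol
Product: 23 {(2R,3R)-3-{[(2R,3S)-3-[(acetyloxy)methyl]-3-methyl-2-(prop-2-en-1-yl)oxiran-2-yl]methyl}-2-[(3Z)-4-iodopent-3-en-1-yl]oxiran-2-yl}methyl acetate, via bis-epoxy diol 22 (not isolated)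
Conditions: Ti(OiPr)4 (0.1 equiv), D-(−)-diethyl tartrate (0.12 equiv), t-BuOOH (1.5 equiv), 4 Å molecular sieves, CH2Cl2, −20 °C; then P(OMe)3 (0.6 equiv); Et3N, DMAP (cat.), Ac2O (3 equiv), −20 → 0 °C
Reagents that add atoms: tert-butyl hydroperoxide, CC(C)(C)OO; acetic anhydride, CC(=O)OC(C)=O
Why: A second Sharpless asymmetric epoxidation, now with the D-(−)-tartrate, sets C9 and C10 (9R,10R) under reagent control on the (E)-allylic alcohol, and in situ acetylation caps both primary alcohols so the polar bis-epoxy diol is never isolated.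

Step 18
Reactants: 23 {(2R,3R)-3-{[(2R,3S)-3-[(acetyloxy)methyl]-3-methyl-2-(prop-2-en-1-yl)oxiran-2-yl]methyl}-2-[(3Z)-4-iodopent-3-en-1-yl]oxiran-2-yl}methyl acetate
Product: 25 {(2R,3R)-3-{[(2S,3S)-3-[(acetyloxy)methyl]-3-methyl-2-(2-oxoethyl)oxiran-2-yl]methyl}-2-[(3Z)-4-iodopent-3-en-1-yl]oxiran-2-yl}methyl acetate, via vicinal diol 24 (not isolated)
Conditions: OsO4 (2 mol %), NaIO4 (4 equiv), 2,6-lutidine, dioxane/H2O 3:1, rt
Reagents that add atoms: osmium tetroxide, O=[Os](=O)(=O)=O; sodium periodate, [Na+].[O-]I(=O)(=O)=O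
Why: Lemieux–Johnson cleavage, in which the monosubstituted alkene is dihydroxylated much faster than the hindered electron-poor vinyl iodide and periodate cleaves the diol to the C5 aldehyde.

Step 19
Reactants: 25 {(2R,3R)-3-{[(2S,3S)-3-[(acetyloxy)methyl]-3-methyl-2-(2-oxoethyl)oxiran-2-yl]methyl}-2-[(3Z)-4-iodopent-3-en-1-yl]oxiran-2-yl}methyl acetate
Product: 26 {(1R,3R,3'S,6Z,10R)-3'-[(acetyloxy)methyl]-5-hydroxy-3',6-dimethylspiro[11-oxabicyclo[8.1.0]undec-6-ene-3,2'-oxiran]-10-yl}methyl acetate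
Conditions: CrCl2 (10 equiv), NiCl2 (0.1 equiv), degassed DMSO, rt, syringe-pump addition to 0.002 M
Reagents that add atoms: none
Why: Intramolecular Nozaki–Hiyama–Kishi coupling, in which the nickel-catalysed alkenylchromium forms with retention of the Z geometry and adds chemoselectively to the aldehyde, closes the ten-membered ring (both C5 epimers are used).

Step 20
Reactants: 26 {(1R,3R,3'S,6Z,10R)-3'-[(acetyloxy)methyl]-5-hydroxy-3',6-dimethylspiro[11-oxabicyclo[8.1.0]undec-6-ene-3,2'-oxiran]-10-yl}methyl acetate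
Product: 27 {(1R,3S,3'S,6Z,10R)-3'-[(acetyloxy)methyl]-3',6-dimethyl-5-oxospiro[11-oxabicyclo[8.1.0]undec-6-ene-3,2'-oxiran]-10-yl}methyl acetate
Conditions: Dess–Martin periodinane, pyridine, CH2Cl2, 0 °C → rt
Reagents that add atoms: none
Why: Buffered Dess–Martin oxidation of the allylic alcohol gives the ring Z-enone without disturbing the oxiranes, the acetates or any stereocentre.

**Compound list**
1 | ethyl 2-methyl-3-oxobutanoate | CCOC(=O)C(C)C(C)=O | starting material
2 | ethyl 5-hydroxy-2-methyl-3-oxopentanoate | CCOC(=O)C(C)C(=O)CCO | intermediate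
3 | 4-hydroxy-3-methyl-5,6-dihydro-2H-pyran-2-one | CC1=C(O)CCOC1=O | intermediate
4 | 3-methyl-2-oxo-5,6-dihydro-2H-pyran-4-yl trifluoromethanesulfonate | CC1=C(OS(=O)(=O)C(F)(F)F)CCOC1=O | intermediate
5 | 3-methyl-4-(prop-2-en-1-yl)-5,6-dihydro-2H-pyran-2-one | CC1=C(CC=C)CCOC1=O | intermediate
6 | (2Z)-2-methyl-3-(prop-2-en-1-yl)pent-2-ene-1,5-diol | OC/C(C)=C(/CC=C)CCO | intermediate
7 | 2-[(2R,3S)-3-(hydroxymethyl)-3-methyl-2-(prop-2-en-1-yl)oxiran-2-yl]ethan-1-ol | C=CC[C@]1(CCO)O[C@@]1(C)CO | intermediate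
8 | 2-[(2R,3S)-3-(hydroxymethyl)-3-methyl-2-(prop-2-en-1-yl)oxiran-2-yl]acetaldehyde | C=CC[C@]1(CC=O)O[C@@]1(C)CO | intermediate
9 | (1S,6R)-1-methyl-6-(prop-2-en-1-yl)-3,7-dioxabicyclo[4.1.0]heptan-4-ol (both anomers) | C=CC[C@]1(CC(O)OC2)O[C@]12C | intermediate
10 | (1S,6R)-1-methyl-6-(prop-2-en-1-yl)-3,7-dioxabicyclo[4.1.0]heptan-4-one | C=CC[C@]1(CC(=O)OC2)O[C@]12C | intermediate
11 | propane-1,3-diol | OCCCO | starting material
12 | 3-{[tert-butyl(dimethyl)silyl]oxy}propan-1-ol | CC(C)(C)[Si](C)(C)OCCCO | intermediate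
13 | 3-{[tert-butyl(dimethyl)silyl]oxy}propanal | CC(C)(C)[Si](C)(C)OCCC=O | intermediate
14 | tert-butyl{[(3Z)-4-iodopent-3-en-1-yl]oxy}dimethylsilane | C/C(I)=C/CCO[Si](C)(C)C(C)(C)C | intermediate
15 | (3Z)-4-iodopent-3-en-1-ol | C/C(I)=C/CCO | intermediate
16 | (2Z)-2,5-diiodopent-2-ene | C/C(I)=C/CCI | intermediate
17 | ethyl (triphenyl-lambda5-phosphanylidene)acetate | CCOC(=O)C=P(c1ccccc1)(c1ccccc1)c1ccccc1 | starting material
18 | [(5Z)-1-ethoxy-6-iodo-1-oxohept-5-en-2-yl]triphenylphosphonium iodide (racemic) | CCOC(=O)C(CC/C=C(/C)I)[P+](c1ccccc1)(c1ccccc1)c1ccccc1.[I-] | intermediate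
19 | ethyl (5Z)-6-iodo-2-(triphenyl-lambda5-phosphanylidene)hept-5-enoate | CCOC(=O)C(CC/C=C(/C)I)=P(c1ccccc1)(c1ccccc1)c1ccccc1 | intermediate
20 | ethyl (2E,5Z)-2-{2-[(2R,3S)-3-(hydroxymethyl)-3-methyl-2-(prop-2-en-1-yl)oxiran-2-yl]ethylidene}-6-iodohept-5-enoate | CCOC(=O)/C(CC/C=C(/C)I)=C/C[C@@]1(CC=C)O[C@@]1(C)CO | intermediate
21 | (2E,5Z)-2-{2-[(2R,3S)-3-(hydroxymethyl)-3-methyl-2-(prop-2-en-1-yl)oxiran-2-yl]ethylidene}-6-iodohept-5-en-1-ol | OC/C(CC/C=C(/C)I)=C/C[C@@]1(CC=C)O[C@@]1(C)CO | intermediate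
22 | {(2R,3R)-3-{[(2R,3S)-3-(hydroxymethyl)-3-methyl-2-(prop-2-en-1-yl)oxiran-2-yl]methyl}-2-[(3Z)-4-iodopent-3-en-1-yl]oxiran-2-yl}methanol | OC[C@@]1(CC/C=C(/C)I)O[C@@H]1C[C@@]1(CC=C)O[C@@]1(C)CO | intermediate
23 | {(2R,3R)-3-{[(2R,3S)-3-[(acetyloxy)methyl]-3-methyl-2-(prop-2-en-1-yl)oxiran-2-yl]methyl}-2-[(3Z)-4-iodopent-3-en-1-yl]oxiran-2-yl}methyl acetate | CC(=O)OC[C@@]1(CC/C=C(/C)I)O[C@@H]1C[C@@]1(CC=C)O[C@@]1(C)COC(C)=O | intermediate
24 | {(2R,3R)-3-{[(2R,3S)-3-[(acetyloxy)methyl]-2-(2,3-dihydroxypropyl)-3-methyloxiran-2-yl]methyl}-2-[(3Z)-4-iodopent-3-en-1-yl]oxiran-2-yl}methyl acetate (carbinol epimers) | CC(=O)OC[C@@]1(CC/C=C(/C)I)O[C@@H]1C[C@@]1(CC(O)CO)O[C@@]1(C)COC(C)=O | intermediate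
25 | {(2R,3R)-3-{[(2S,3S)-3-[(acetyloxy)methyl]-3-methyl-2-(2-oxoethyl)oxiran-2-yl]methyl}-2-[(3Z)-4-iodopent-3-en-1-yl]oxiran-2-yl}methyl acetate | CC(=O)OC[C@@]1(CC/C=C(/C)I)O[C@@H]1C[C@@]1(CC=O)O[C@@]1(C)COC(C)=O | intermediate
26 | {(1R,3R,3'S,6Z,10R)-3'-[(acetyloxy)methyl]-5-hydroxy-3',6-dimethylspiro[11-oxabicyclo[8.1.0]undec-6-ene-3,2'-oxiran]-10-yl}methyl acetate (C5 epimers) | CC(=O)OC[C@]12CC/C=C(/C)C(O)C[C@]3(C[C@H]1O2)O[C@@]3(C)COC(C)=O | intermediate
27 | {(1R,3S,3'S,6Z,10R)-3'-[(acetyloxy)methyl]-3',6-dimethyl-5-oxospiro[11-oxabicyclo[8.1.0]undec-6-ene-3,2'-oxiran]-10-yl}methyl acetate (CNP0185847.4) | CC(=O)OC[C@]12CC/C=C(/C)C(=O)C[C@]3(C[C@H]1O2)O[C@@]3(C)COC(C)=O | target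

**Step count and risks**

Total step count: 20 (east 1–7, west 8–14, union and endgame 15–20). Longest linear sequence: 13 steps (1–7 then 15–20; the west branch 8–14 then 15–20 is equally long), which is 65 % of the total.

Most likely to fail, first: step 19. A ten-membered ring must close against transannular strain and oligomerisation, and the β,γ-epoxy aldehyde meets Lewis-acidic chromium salts. Fallback: close the ring one stage earlier, on the enoate, and build the second oxirane on the macrocycle. It sets out from 20 and comes back at 26. Acylation of 20 (pivaloyl chloride, pyridine, DMAP) gives the pivalate ester F1. OsO4/NaIO4 cleavage of its terminal alkene, which is faster than attack on the conjugated enoate or the vinyl iodide, gives the epoxy aldehyde F2. CrCl2/NiCl2 ring closure at high dilution, now with one oxirane fewer and a rigid ring-cis enoate turn, gives the macrocyclic allylic alcohol F3. Silylation (TBSOTf, 2,6-lutidine) gives the silyl ether F4. iBu2AlH reduces the ester and removes the pivalate to give the macrocyclic diol F5. Sharpless epoxidation with D-(−)-diethyl tartrate gives the bis-epoxy diol F6. Ac2O/pyridine gives the diacetate silyl ether F7, and HF·pyridine then frees the C5 hydroxyl to give 26.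

Second: step 15. Only a small share of the lactol is open, the ylide is α-branched and slow, and heating a β,γ-epoxy aldehyde invites β-elimination or oxa-Michael closure of the product. Fallback: carry the aldehyde free instead of as a lactol by protecting-group differentiation. It sets out from 7 and comes back at 21. TBSCl/imidazole at −20 °C silylates the unhindered primary hydroxyl of 7 to give the silyl ether F8. Ac2O/pyridine gives the acetate F9. HF·pyridine gives the hydroxy acetate F10. Dess–Martin oxidation gives the free epoxy aldehyde F11, which cannot close to a lactol. Wittig reaction with 19 at room temperature gives the enoate acetate F12, and iBu2AlH reduces the ester and cleaves the acetate to give 21.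

Third: step 13. SN2 alkylation of a stabilised ylide by an unactivated homoallylic iodide is slow and competes with transylidation and with E2 to the iododiene. Fallback: use a phosphonate carbanion in place of the ylide. It sets out from 16 and comes back at 20. Alkylation of the sodium salt of triethyl phosphonoacetate (NaH, DMF, 50 °C) with 16 gives the phosphonate F13. Horner–Wadsworth–Emmons olefination of lactol 9 with F13 (LiCl, DBU, MeCN) gives 20, bypassing 17–19.

**Further compounds**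
F1 | step 19 | ethyl (2E,5Z)-2-{2-[(2R,3S)-3-{[(2,2-dimethylpropanoyl)oxy]methyl}-3-methyl-2-(prop-2-en-1-yl)oxiran-2-yl]ethylidene}-6-iodohept-5-enoate | CCOC(=O)/C(CC/C=C(/C)I)=C/C[C@@]1(CC=C)O[C@@]1(C)COC(=O)C(C)(C)C
F2 | step 19 | ethyl (2E,5Z)-2-{2-[(2S,3S)-3-{[(2,2-dimethylpropanoyl)oxy]methyl}-3-methyl-2-(2-oxoethyl)oxiran-2-yl]ethylidene}-6-iodohept-5-enoate | CCOC(=O)/C(CC/C=C(/C)I)=C/C[C@@]1(CC=O)O[C@@]1(C)COC(=O)C(C)(C)C
F3 | step 19 | ethyl (2S,3S,5E,9Z)-2-{[(2,2-dimethylpropanoyl)oxy]methyl}-11-hydroxy-2,10-dimethyl-1-oxaspiro[2.9]dodeca-5,9-diene-6-carboxylate (C11 epimers) | CCOC(=O)/C1=C/C[C@@]2(CC(O)/C(C)=C\CC1)O[C@@]2(C)COC(=O)C(C)(C)C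
F4 | step 19 | ethyl (2S,3S,5E,9Z)-11-{[tert-butyl(dimethyl)silyl]oxy}-2-{[(2,2-dimethylpropanoyl)oxy]methyl}-2,10-dimethyl-1-oxaspiro[2.9]dodeca-5,9-diene-6-carboxylate | CCOC(=O)/C1=C/C[C@@]2(CC(O[Si](C)(C)C(C)(C)C)/C(C)=C\CC1)O[C@@]2(C)COC(=O)C(C)(C)C
F5 | step 19 | [(2S,3S,5E,9Z)-11-{[tert-butyl(dimethyl)silyl]oxy}-2,10-dimethyl-1-oxaspiro[2.9]dodeca-5,9-diene-2,6-diyl]dimethanol | OC/C1=C/C[C@@]2(CC(O[Si](C)(C)C(C)(C)C)/C(C)=C\CC1)O[C@@]2(C)CO
F6 | step 19 | [(1R,3S,3'S,6Z,10R)-5-{[tert-butyl(dimethyl)silyl]oxy}-3',6-dimethylspiro[11-oxabicyclo[8.1.0]undec-6-ene-3,2'-oxirane]-3',10-diyl]dimethanol | OC[C@]12CC/C=C(/C)C(O[Si](C)(C)C(C)(C)C)C[C@]3(C[C@H]1O2)O[C@@]3(C)CO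
F7 | step 19 | {(1R,3S,3'S,6Z,10R)-3'-[(acetyloxy)methyl]-5-{[tert-butyl(dimethyl)silyl]oxy}-3',6-dimethylspiro[11-oxabicyclo[8.1.0]undec-6-ene-3,2'-oxiran]-10-yl}methyl acetate | CC(=O)OC[C@]12CC/C=C(/C)C(O[Si](C)(C)C(C)(C)C)C[C@]3(C[C@H]1O2)O[C@@]3(C)COC(C)=O
F8 | step 15 | [(2S,3R)-3-(2-{[tert-butyl(dimethyl)silyl]oxy}ethyl)-2-methyl-3-(prop-2-en-1-yl)oxiran-2-yl]methanol | C=CC[C@]1(CCO[Si](C)(C)C(C)(C)C)O[C@@]1(C)CO
F9 | step 15 | [(2S,3R)-3-(2-{[tert-butyl(dimethyl)silyl]oxy}ethyl)-2-methyl-3-(prop-2-en-1-yl)oxiran-2-yl]methyl acetate | C=CC[C@]1(CCO[Si](C)(C)C(C)(C)C)O[C@@]1(C)COC(C)=O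
F10 | step 15 | [(2S,3R)-3-(2-hydroxyethyl)-2-methyl-3-(prop-2-en-1-yl)oxiran-2-yl]methyl acetate | C=CC[C@]1(CCO)O[C@@]1(C)COC(C)=O
F11 | step 15 | [(2S,3R)-2-methyl-3-(2-oxoethyl)-3-(prop-2-en-1-yl)oxiran-2-yl]methyl acetate | C=CC[C@]1(CC=O)O[C@@]1(C)COC(C)=O
F12 | step 15 | ethyl (2E,5Z)-2-{2-[(2R,3S)-3-[(acetyloxy)methyl]-3-methyl-2-(prop-2-en-1-yl)oxiran-2-yl]ethylidene}-6-iodohept-5-enoate | CCOC(=O)/C(CC/C=C(/C)I)=C/C[C@@]1(CC=C)O[C@@]1(C)COC(C)=O
F13 | step 13 | ethyl (5Z)-2-(diethoxyphosphoryl)-6-iodohept-5-enoate (racemic) | CCOC(=O)C(CC/C=C(/C)I)P(=O)(OCC)OCC
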